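## Structural features

CNP0192765.0 is an octamer of phloroglucinol: eight benzene rings (lettered A to H in the order of the SMILES string), sixteen free phenols, no sp3 carbon and no stereocentre. Atoms are labelled by ring letter and position: b1 (O to ring A), b2 (OH), b3 (H), b4 (OH), b5 (bond to c6), b6 (furan O); c1 (furan O), c2 (H), c3 (OH), c4 (O to d6), c5 (O to d1), c6; d1, d2 (OH), d3 (H), d4 (OH), d5 (O to e1), d6; e6–f1 is the biaryl bond, and f6–O–g1 and g6–O–h1 are the last two ethers. Rings B and C are fused through a furan and rings C and D through a 1,4-dioxin, giving an angular benzofuro-dibenzodioxin that carries ring A on b1; ring D passes its d5 oxygen to ring E, E is bound to F by a tetra-ortho-oxygenated biaryl bond, and F, G and H follow as diaryl ethers. Every ether oxygen stands on a carbon flanked by oxygenated or arylated carbons, so each diaryl ether is tri- or tetra-ortho-substituted. The E–F axis carries four different ortho substituents, but the structure gives it no descriptor. Fragile features are the electron-rich, air-sensitive polyphenol and the 2,2'-biphenol of rings E and F, which can cyclise to a dibenzofuran with loss of water under acid. The real difficulty is ring D within the core: five adjacent carbons bear oxygen, and the dioxin bond at d6 lies between two aryloxy-bearing carbons of a very electron-rich ring, where a leaving group is hard to place and a substitution hard to run. The key step exploits that the d4 hydroxyl is para to the dioxin oxygen on d1 and that d6 is ortho to d1: two-electron oxidation of a d4 phenol makes d1 a ketal carbon and d6 the β-carbon of a dienone, six atoms away from the phenol oxygen on c4.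

## Logic of the disconnections

35 ⇒ 34. The fifteen O–CH3 bonds are cut, so that every phenol except d4–OH is a methyl ether. This masks the oxidation-prone polyphenol until the end and needs one type of protecting group only. The forward step must cleave fifteen aryl methyl ethers without breaking a diaryl ether and without dehydrating the E–F biphenol.

34 ⇒ 31. The dioxin bond O(c4)–d6 is cut, methanol is formally added back across d1/d6, and the c4 oxygen carries a fluoride-labile acetal. In one sentence: the dioxin is closed, and the fifth oxygen of ring D introduced, by conjugate addition of the ring-C phenoxide to a ring-D quinone monoketal that is already tied to ring C through its ketal carbon, followed by loss of methanol. This copies the presumed oxidative C–O coupling by which eckol-type dioxins arise. The gain is that d6 is a C–H carbon in 31, that ring D needs four oxygens only and no leaving group, and that both halves of the molecule are already joined. The demand is that the phenoxide adds to d6 and not to d2, that it does so before any acid is present, and that the adduct then loses methanol to re-aromatise.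

31 ⇒ 30. The d1–OCH3 bond is cut and the dienone is returned to the phenol. 30 is an ordinary triaryl ether; the forward oxidation needs d4–OH to be the only free phenol, with methanol capturing the para position d1.

30 ⇒ 28 ⇒ 27 + 9, and 27 ⇒ 24 + 26. The d4–O bond is traced back to a formyl group, and the aryl ether bonds d5–O(e1) and d1–O(c5) are cut. The formyl group activates both carbons of 26 for substitution and later becomes the d4 hydroxyl. Ring D thus comes from a one-step building block, and the left half 24 and the right half 9 are complete before they meet. The fluoride must be displaced first (by 24, at d1), the bromide second (by 9, at d5), and the aldehyde must be the only one in 28.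

9 ⇒ 8 + 4; 4 ⇒ 2 + 3; 2 ⇒ 1. The ether bonds f6–O(g1) and g6–O(h1) are cut. Rings G and H then come from one dibromide 2 whose two C–Br bonds differ in hindrance and electron density. The forward couplings must take place at the less hindered bromide of 2 first, and only once on the symmetrical diol 8.

8 ⇒ 7 ⇒ 6 ⇒ 5 ⇒ 1. The two phenol C–O bonds are traced back through C–B bonds to C–Br bonds, and the biaryl bond e6–f1 is cut into two molecules of 5. The tetra-ortho-substituted biaryl is made by homocoupling of two identical halves, so it raises no regiochemical question. The iodination of 1 must occur next to the bromine, the coupling must take place at C–I only, and the oxygens must enter through boron, so that a free hydroxyl never faces a carbon–metal bond on the neighbouring ring, which would close a dibenzofuran.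

24 ⇒ 23 ⇒ 22 ⇒ 21 + 15. The sulfonate on c5–O is restored, and then the furan bond b5–c6 and the ether bond b6–O(c1) are cut. The bromine on c6 of 21 decides on which side of ring C the furan closes, and ring B has a single free ortho position. The forward ether formation must use the iodide of 15 and leave the bromide of 21 for the ring closure.

21 ⇒ 19 ⇒ 18 ⇒ 17 ⇒ 16. The c1–O bond is traced back to a formyl group, and the sulfonate S–O bond, the c6–Br bond and the acetal O–C bond on c4 are cut. All six positions of ring C are then already present, correctly placed, in 16. The two adjacent hydroxyls must be told apart and the bromine placed between the formyl group and the free hydroxyl.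

15 ⇒ 14 ⇒ 12 ⇒ 10 + 11. The b4–OCH3 bond is cut, the b4–O bond is traced back to a formyl group, and the ether bond b1–O to ring A is cut. The iodine of 10 marks b6. The O-arylation must tolerate the iodide.

26 ⇒ 25. The C–Br bond is cut; the bromination must go para to the methoxy group.

## Other disconnections considered

Alternative 1: The first plan that comes to mind cuts both dioxin C–O bonds and every diaryl ether as Ullmann or SNAr couplings of halogenated, fully oxygenated arenes. Ring D would come from 5,6-dibromovanillin as the aryl ether 2,3-dibromo-4-(3,5-dimethoxyphenoxy)-5-methoxybenzaldehyde A1, and the forward key step would be a twofold etherification of A1 with the catechol 6-(3,5-dimethoxyphenoxy)-3,7,9-trimethoxydibenzo[b,d]furan-1,2-diol A2. The chosen plan is preferred on three grounds. The two hydroxyls of A2 and the two bromides of A1 can pair in two orientations, and the orientation can be lost again by Smiles rearrangement, so regioisomeric dioxins are expected. The bromide between two oxygenated carbons is the most hindered electrophile of the whole molecule. And ring E can enter only as a plain ring, so the E–F bond would have to be made after a late halogenation among many equally activated rings, which costs steps.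

Alternative 2: Ring D is taken back to a quinone, 2,3-dibromo-5-methoxy-1,4-benzoquinone A3. A first addition–elimination with 9 would give 3-bromo-5-methoxy-2-(BIAR-oxy)-1,4-benzoquinone A4, a second one with a ring-C phenol would place the other aryl ether on the neighbouring carbon, and reduction and a copper-mediated closure would follow. This is attractive because no metal is needed for the two hindered ethers. In A4, however, the second phenoxide should add preferentially to the carbon that already bears the aryloxy group, because the developing carbanion is stabilised by the adjacent C–Br. That expels the first aryloxide and scrambles the order of the two substituents on ring D. The closure also needs a halogen on ring C. The chosen plan fixes the order with a true aryl ether at d1 and needs no leaving group at d6.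

Alternative 3: The E–F biaryl bond is cut last. A Suzuki coupling would join the bromide 2-bromo-1-[2,4-dimethoxy-6-(2,4,6-trimethoxyphenoxy)phenoxy]-3,5-dimethoxybenzene A5 to the ring-E pinacol boronate of the fully methylated pentacyclic core, A6. A tetra-ortho-substituted biaryl would then have to be formed between two large partners at the end; 2,6-dioxygenated arylboron compounds protodeboronate easily; and an oxidative (anodic) variant could not distinguish the biaryl positions from the activated positions of the other electron-rich rings. The chosen plan makes this bond in step 4 by homocoupling of a small symmetrical arene.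

Key step: step 23

Remark on stereochemistry: the target has no stereocentre and its SMILES gives no descriptor for the E–F axis; the axis is treated as configurationally undefined and nothing in the route controls it.
Remark on names: SEM = [2-(trimethylsilyl)ethoxy]methyl; DBF = the 6-(3,5-dimethoxyphenoxy)-3,7,9-trimethoxy-2-(SEM-oxy)dibenzo[b,d]furan-1-yl group of 24; BIAR = the 2'-[2,4-dimethoxy-6-(2,4,6-trimethoxyphenoxy)phenoxy]-4,4',6,6'-tetramethoxy-[1,1'-biphenyl]-2-yl group of 9.

## Route

Step 1
Reactants: 1 1-bromo-3,5-dimethoxybenzene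
Product: 2 1,2-dibromo-3,5-dimethoxybenzene
Conditions: NBS, MeCN, 0 to 25 °C
Reagents that add atoms: N-bromosuccinimide, O=C1CCC(=O)N1Br
Why: Electrophilic aromatic bromination; in a 5-substituted resorcinol dimethyl ether the position para to one methoxy group and ortho to the other (next to the bromine) should be attacked in preference to the position flanked by both methoxy groups.

Step 2
Reactants: 2 1,2-dibromo-3,5-dimethoxybenzene; 3 2,4,6-trimethoxyphenol
Product: 4 2-bromo-1,5-dimethoxy-3-(2,4,6-trimethoxyphenoxy)benzene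
Conditions: CuI (10 mol%), picolinic acid (20 mol%), K3PO4, DMSO, 100 °C
Reagents that add atoms: none
Why: Ullmann diaryl ether synthesis with a ligated monovalent copper catalyst; the C1–Br bond of 2 is meta to both methoxy groups and has a free ortho position, whereas C2–Br is ortho/para to both donors and flanked on both sides, so the hindered phenoxide should enter at C1 only and the second bromide is kept for step 7.

Step 3
Reactants: 1 1-bromo-3,5-dimethoxybenzene
Product: 5 1-bromo-2-iodo-3,5-dimethoxybenzene
Conditions: NIS, CF3CO2H (cat.), MeCN, 25 °C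
Reagents that add atoms: N-iodosuccinimide, O=C1CCC(=O)N1I
Why: Electrophilic iodination with the same positional preference as in step 1 (para to one methoxy group, next to bromine).

Step 4
Reactants: 5 1-bromo-2-iodo-3,5-dimethoxybenzene; 5 1-bromo-2-iodo-3,5-dimethoxybenzene
Product: 6 2,2'-dibromo-4,4',6,6'-tetramethoxy-1,1'-biphenyl
Conditions: Cu powder (3 equiv), DMF, 140 °C
Reagents that add atoms: none
Why: Classical Ullmann reductive homocoupling, in which two molecules of 5 are joined at their iodine-bearing carbons; copper inserts into the weaker C–I bond only, so the tetra-ortho-substituted biaryl bond (the future e6–f1 bond) is made on a symmetrical substrate and both bromides survive.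

Step 5
Reactants: 6 2,2'-dibromo-4,4',6,6'-tetramethoxy-1,1'-biphenyl
Product: 7 2,2'-(4,4',6,6'-tetramethoxy-[1,1'-biphenyl]-2,2'-diyl)bis(4,4,5,5-tetramethyl-1,3,2-dioxaborolane)
Conditions: bis(pinacolato)diboron (3 equiv), PdCl2(dppf) (5 mol%), KOAc, 1,4-dioxane, 100 °C
Reagents that add atoms: bis(pinacolato)diboron, CC1(C)OB(OC1(C)C)B1OC(C)(C)C(C)(C)O1
Why: Miyaura borylation of both C–Br bonds, which are meta to the methoxy groups and have one free ortho position; no hydroxyl is present at this stage, so the arylpalladium intermediate cannot be trapped by the neighbouring ring as a dibenzofuran.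

Step 6
Reactants: 7 2,2'-(4,4',6,6'-tetramethoxy-[1,1'-biphenyl]-2,2'-diyl)bis(4,4,5,5-tetramethyl-1,3,2-dioxaborolane)
Product: 8 4,4',6,6'-tetramethoxy-[1,1'-biphenyl]-2,2'-diol
Conditions: H2O2 (30% aq.), NaOH (aq.), THF, 0 to 25 °C; then aq. NH4Cl
Reagents that add atoms: hydrogen peroxide, OO
Why: Oxidation of the arylboronates; hydroperoxide adds to boron, the aryl group shifts from boron to oxygen at the same carbon, and hydrolysis gives the C2-symmetric biphenol with both hydroxyls at the former C–Br positions.

Step 7
Reactants: 8 4,4',6,6'-tetramethoxy-[1,1'-biphenyl]-2,2'-diol; 4 2-bromo-1,5-dimethoxy-3-(2,4,6-trimethoxyphenoxy)benzene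
Product: 9 2'-[2,4-dimethoxy-6-(2,4,6-trimethoxyphenoxy)phenoxy]-4,4',6,6'-tetramethoxy-[1,1'-biphenyl]-2-ol
Conditions: 8 (3 equiv), Pd(OAc)2 (5 mol%), tBuXPhos (7.5 mol%), K3PO4, toluene, 110 °C
Reagents that add atoms: none
Why: Palladium-catalysed C–O cross-coupling of a 2,6-disubstituted aryl bromide with an ortho-substituted phenol, for which bulky di-tert-butyl biarylphosphines favour the C–O reductive elimination; the excess of symmetrical 8 should hold the reaction at the mono-ether, unreacted 8 can be recovered, and the biphenyl carries no halogen that the remaining hydroxyl could displace.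

Step 8
Reactants: 10 4-hydroxy-3-iodo-5-methoxybenzaldehyde; 11 (3,5-dimethoxyphenyl)boronic acid
Product: 12 4-(3,5-dimethoxyphenoxy)-3-iodo-5-methoxybenzaldehyde
Conditions: Cu(OAc)2 (1.5 equiv), pyridine, 4 Å molecular sieves, CH2Cl2, air, 25 °C
Reagents that add atoms: none
Why: Chan–Lam oxidative O-arylation at room temperature, which leaves the C–I bond and the aldehyde untouched; the phenol is the only nucleophile.

Step 9
Reactants: 12 4-(3,5-dimethoxyphenoxy)-3-iodo-5-methoxybenzaldehyde
Product: 14 4-(3,5-dimethoxyphenoxy)-3-iodo-5-methoxyphenol, via aryl formate 13 (not isolated)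
Conditions: mCPBA, CH2Cl2, 0 to 25 °C; then K2CO3 (cat.), MeOH, 25 °C
Reagents that add atoms: 3-chloroperoxybenzoic acid, OOC(=O)c1cccc(Cl)c1
Why: Dakin-type Baeyer–Villiger oxidation; the electron-rich aryl group (para-aryloxy) migrates in the peroxyacid adduct to give the formate, which methanol then cleaves.

Step 10
Reactants: 14 4-(3,5-dimethoxyphenoxy)-3-iodo-5-methoxyphenol
Product: 15 2-(3,5-dimethoxyphenoxy)-1-iodo-3,5-dimethoxybenzene
Conditions: MeI, K2CO3, DMF, 25 °C
Reagents that add atoms: iodomethane, CI
Why: Williamson O-methylation of the only phenol; the methyl ether masks the future b4 hydroxyl until step 24.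

Step 11
Reactants: 16 3,4-dihydroxy-5-methoxybenzaldehyde
Product: 17 3-hydroxy-5-methoxy-4-(SEM-oxy)benzaldehyde
Conditions: SEMCl (1.05 equiv), iPr2NEt, CH2Cl2, 0 °C
Reagents that add atoms: 2-(trimethylsilyl)ethoxymethyl chloride, C[Si](C)(C)CCOCCl
Why: Selective O-alkylation of the 4-hydroxyl, which is para to the formyl group and so the more acidic one; the acetal is stable to all later bases and is removed by fluoride.

Step 12
Reactants: 17 3-hydroxy-5-methoxy-4-(SEM-oxy)benzaldehyde
Product: 18 2-bromo-3-hydroxy-5-methoxy-4-(SEM-oxy)benzaldehyde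
Conditions: NBS, MeCN, 0 °C
Reagents that add atoms: N-bromosuccinimide, O=C1CCC(=O)N1Br
Why: Electrophilic bromination; the free 3-hydroxyl directs ortho and the 5-methoxy group para to the same carbon (C2, between CHO and OH), the position normally brominated in 3-hydroxy-4-alkoxybenzaldehydes, and this places the halogen on the future c6.

Step 13
Reactants: 18 2-bromo-3-hydroxy-5-methoxy-4-(SEM-oxy)benzaldehyde
Product: 19 2-bromo-3-formyl-5-methoxy-6-(SEM-oxy)phenyl methanesulfonate
Conditions: MsCl, Et3N, CH2Cl2, 0 °C
Reagents that add atoms: methanesulfonyl chloride, CS(Cl)(=O)=O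
Why: Sulfonylation of the remaining phenol; the methanesulfonate should survive the Baeyer–Villiger, copper and palladium steps, carries no aryl C–H bond that the arylpalladium of step 16 could attack to form a cyclic sulfonate, and is cleaved by hydroxide without touching the SEM ether.

Step 14
Reactants: 19 2-bromo-3-formyl-5-methoxy-6-(SEM-oxy)phenyl methanesulfonate
Product: 21 2-bromo-3-hydroxy-5-methoxy-6-(SEM-oxy)phenyl methanesulfonate, via aryl formate 20 (not isolated)
Conditions: mCPBA, CH2Cl2, 0 to 25 °C; then K2CO3 (cat.), MeOH, 0 °C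
Reagents that add atoms: 3-chloroperoxybenzoic acid, OOC(=O)c1cccc(Cl)c1
Why: Dakin-type Baeyer–Villiger oxidation (aryl migration favoured by the para oxygen) followed by mild methanolysis of the formate, which the sulfonate and the acetal tolerate; this sets free the future furan oxygen on c1.

Step 15
Reactants: 21 2-bromo-3-hydroxy-5-methoxy-6-(SEM-oxy)phenyl methanesulfonate; 15 2-(3,5-dimethoxyphenoxy)-1-iodo-3,5-dimethoxybenzene
Product: 22 2-bromo-3-[2-(3,5-dimethoxyphenoxy)-3,5-dimethoxyphenoxy]-5-methoxy-6-(SEM-oxy)phenyl methanesulfonate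
Conditions: CuI (10 mol%), picolinic acid (20 mol%), K3PO4, DMSO, 85 °C
Reagents that add atoms: none
Why: Ullmann diaryl ether synthesis; the monovalent copper catalyst should react with the aryl iodide of 15 at 85 °C, while the bromide of 21 (ortho to the phenoxide, flanked on both sides) and the sulfonate are expected to stay intact.

Step 16
Reactants: 22 2-bromo-3-[2-(3,5-dimethoxyphenoxy)-3,5-dimethoxyphenoxy]-5-methoxy-6-(SEM-oxy)phenyl methanesulfonate
Product: 23 6-(3,5-dimethoxyphenoxy)-3,7,9-trimethoxy-2-(SEM-oxy)dibenzo[b,d]furan-1-yl methanesulfonate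
Conditions: Pd(OAc)2 (5 mol%), PCy3·HBF4 (10 mol%), K2CO3, DMA, 130 °C
Reagents that add atoms: none
Why: Palladium-catalysed intramolecular direct arylation (concerted metalation–deprotonation); oxidative addition into the only C–Br bond and C–H cleavage at b5, the single free ortho position of ring B, close the furan, so the angular fusion is fixed by the bromine set in step 12.

Step 17
Reactants: 23 6-(3,5-dimethoxyphenoxy)-3,7,9-trimethoxy-2-(SEM-oxy)dibenzo[b,d]furan-1-yl methanesulfonate
Product: 24 6-(3,5-dimethoxyphenoxy)-3,7,9-trimethoxy-2-(SEM-oxy)dibenzo[b,d]furan-1-ol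
Conditions: KOH, MeOH/THF, 60 °C; then aq. NH4Cl
Reagents that add atoms: none
Why: Cleavage of the aryl methanesulfonate by hydroxide at sulfur; methyl ethers and the SEM acetal are inert to hydroxide, so c5–OH is the only hydroxyl set free.

Step 18
Reactants: 25 4-fluoro-3-methoxybenzaldehyde
Product: 26 2-bromo-4-fluoro-5-methoxybenzaldehyde
Conditions: Br2, AcOH, 25 °C
Reagents that add atoms: bromine, BrBr
Why: Electrophilic bromination para to the methoxy group (ortho to the formyl group), the usual position in 3-methoxybenzaldehydes; this places the bromine on the future d5.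

Step 19
Reactants: 24 6-(3,5-dimethoxyphenoxy)-3,7,9-trimethoxy-2-(SEM-oxy)dibenzo[b,d]furan-1-ol; 26 2-bromo-4-fluoro-5-methoxybenzaldehyde
Product: 27 2-bromo-4-(DBF-oxy)-5-methoxybenzaldehyde
Conditions: Cs2CO3, DMSO, 80 °C
Reagents that add atoms: none
Why: Nucleophilic aromatic substitution by addition–elimination; fluoride para to the formyl group should be displaced far faster than the ortho bromide, so the hindered phenoxide of 24 is fixed on d1 as a stable diaryl ether, which defines the orientation of the later dioxin ring.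

Step 20
Reactants: 27 2-bromo-4-(DBF-oxy)-5-methoxybenzaldehyde; 9 2'-[2,4-dimethoxy-6-(2,4,6-trimethoxyphenoxy)phenoxy]-4,4',6,6'-tetramethoxy-[1,1'-biphenyl]-2-ol
Product: 28 2-(BIAR-oxy)-4-(DBF-oxy)-5-methoxybenzaldehyde
Conditions: CuI (20 mol%), 2,2,6,6-tetramethylheptane-3,5-dione (40 mol%), Cs2CO3, NMP, 110 °C
Reagents that add atoms: none
Why: Ullmann diaryl ether synthesis at the only carbon–halogen bond of 27, which is activated by the ortho formyl group and has a free ortho position; the aldehyde, the SEM acetal and the methyl ethers are stable to Cs2CO3.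

Step 21
Reactants: 28 2-(BIAR-oxy)-4-(DBF-oxy)-5-methoxybenzaldehyde
Product: 30 2-(BIAR-oxy)-4-(DBF-oxy)-5-methoxyphenol, via aryl formate 29 (not isolated)
Conditions: mCPBA, CH2Cl2, 0 °C; then K2CO3 (cat.), MeOH, 0 °C
Reagents that add atoms: 3-chloroperoxybenzoic acid, OOC(=O)c1cccc(Cl)c1
Why: Dakin-type Baeyer–Villiger oxidation of the single aldehyde; the ring-D aryl group (ortho- and para-aryloxy) migrates, and methanolysis of the formate unveils d4–OH, the only free hydroxyl of 30.

Step 22
Reactants: 30 2-(BIAR-oxy)-4-(DBF-oxy)-5-methoxyphenol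
Product: 31 2-(BIAR-oxy)-4-(DBF-oxy)-4,5-dimethoxycyclohexa-2,5-dien-1-one
Conditions: PhI(OAc)2 (1.1 equiv), MeOH/CH2Cl2, 0 °C
Reagents that add atoms: methanol, CO
Why: Oxidative dearomatisation of a para-oxygenated phenol with a trivalent iodine reagent; the phenoxonium ion from the only free phenol is trapped by methanol at the para carbon d1 to give the mixed methyl aryl quinone monoketal (d1 formed as a racemic, transient stereocentre), and the methyl ethers of the other rings should not be oxidised by PhI(OAc)2 in methanol without acid activation.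

Step 23
Reactants: 31 2-(BIAR-oxy)-4-(DBF-oxy)-4,5-dimethoxycyclohexa-2,5-dien-1-one
Product: 34 pentadeca-O-methyl ether of 35 (free OH on d4), via desilylated dienone 32 (not isolated), via cyclised ketal 33 (not isolated)
Conditions: Bu4NF (3 equiv), THF, 45 °C; then CF3CO2H, CH2Cl2, 0 to 25 °C
Reagents that add atoms: none
Why: Proposed new method: fluoride removes the SEM group and frees the c4 phenoxide (32), which should add in a conjugate sense to d6, the unsubstituted β-carbon of the cross-conjugated dienone, closing the 1,4-dioxin by a 6-exo-trig mode (33); acid then ionises the ketal with loss of methanol, and loss of the d6 proton and enolisation re-aromatise ring D and return d4–OH, so the net result is a dehydrogenative C–O coupling that installs the fifth oxygen of ring D. The closest known reaction types are the conjugate addition of heteroatom nucleophiles to quinone monoketals with eliminative aromatisation to 3-substituted 4-alkoxyphenols, and the intramolecular oxa-Michael addition of phenols to cyclohexadienones. The orientation of the dioxin (c5–O–d1, c4–O–d6) is fixed by the aryl ether made in step 19, because the tethered phenoxide can reach only the two carbons next to d1. Of these, d2 bears a methoxy group, is a poorer acceptor and cannot lead to an arene, so material that adds there can only return, whereas addition at d6 is made irreversible by the aromatisation. The α-carbon d5 with the ether to ring E is not an acceptor position, and a carbon nucleophile of ring E would have to close by a 5-endo mode and is not activated under basic conditions. The phenoxide must add before any acid is present, since acid on the free phenol could form a spiroketal at d1 and exchange the two ring-C oxygens; the fluoride-labile protecting group secures this order. The three sp3 centres of 33 are transient and no stereocentre remains.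

Step 24
Reactants: 34 pentadeca-O-methyl ether of 35 (free OH on d4)
Product: 35 CNP0192765.0
Conditions: BBr3 (excess), CH2Cl2, −78 to 25 °C; then H2O, argon
Reagents that add atoms: none
Why: Exhaustive Lewis-acid demethylation of fifteen aryl methyl ethers; diaryl ethers, the furan and the dioxin are not cleaved by BBr3, and cold aqueous work-up under inert gas should limit cyclodehydration of the E–F biphenol and air oxidation.

## Compound list

1 | 1-bromo-3,5-dimethoxybenzene | COc1cc(Br)cc(OC)c1 | starting material
2 | 1,2-dibromo-3,5-dimethoxybenzene | COc1cc(Br)c(Br)c(OC)c1 | intermediate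
3 | 2,4,6-trimethoxyphenol | COc1cc(OC)c(O)c(OC)c1 | starting material
4 | 2-bromo-1,5-dimethoxy-3-(2,4,6-trimethoxyphenoxy)benzene | COc1cc(OC)c(Br)c(Oc2c(OC)cc(OC)cc2OC)c1 | intermediate
5 | 1-bromo-2-iodo-3,5-dimethoxybenzene | COc1cc(Br)c(I)c(OC)c1 | intermediate
6 | 2,2'-dibromo-4,4',6,6'-tetramethoxy-1,1'-biphenyl | COc1cc(Br)c(-c2c(Br)cc(OC)cc2OC)c(OC)c1 | intermediate
7 | 2,2'-(4,4',6,6'-tetramethoxy-[1,1'-biphenyl]-2,2'-diyl)bis(4,4,5,5-tetramethyl-1,3,2-dioxaborolane) | COc1cc(B2OC(C)(C)C(C)(C)O2)c(-c2c(B3OC(C)(C)C(C)(C)O3)cc(OC)cc2OC)c(OC)c1 | intermediate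
8 | 4,4',6,6'-tetramethoxy-[1,1'-biphenyl]-2,2'-diol | COc1cc(O)c(-c2c(O)cc(OC)cc2OC)c(OC)c1 | intermediate
9 | 2'-[2,4-dimethoxy-6-(2,4,6-trimethoxyphenoxy)phenoxy]-4,4',6,6'-tetramethoxy-[1,1'-biphenyl]-2-ol | COc1cc(O)c(-c2c(OC)cc(OC)cc2Oc2c(OC)cc(OC)cc2Oc2c(OC)cc(OC)cc2OC)c(OC)c1 | intermediate
10 | 4-hydroxy-3-iodo-5-methoxybenzaldehyde (5-iodovanillin) | COc1cc(C=O)cc(I)c1O | starting material
11 | (3,5-dimethoxyphenyl)boronic acid | COc1cc(OC)cc(B(O)O)c1 | starting material
12 | 4-(3,5-dimethoxyphenoxy)-3-iodo-5-methoxybenzaldehyde | COc1cc(OC)cc(Oc2c(I)cc(C=O)cc2OC)c1 | intermediate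
13 | 4-(3,5-dimethoxyphenoxy)-3-iodo-5-methoxyphenyl formate | COc1cc(OC)cc(Oc2c(I)cc(OC=O)cc2OC)c1 | intermediate
14 | 4-(3,5-dimethoxyphenoxy)-3-iodo-5-methoxyphenol | COc1cc(OC)cc(Oc2c(I)cc(O)cc2OC)c1 | intermediate
15 | 2-(3,5-dimethoxyphenoxy)-1-iodo-3,5-dimethoxybenzene | COc1cc(OC)cc(Oc2c(I)cc(OC)cc2OC)c1 | intermediate
16 | 3,4-dihydroxy-5-methoxybenzaldehyde (5-hydroxyvanillin) | COc1cc(C=O)cc(O)c1O | starting material
17 | 3-hydroxy-5-methoxy-4-{[2-(trimethylsilyl)ethoxy]methoxy}benzaldehyde | COc1cc(C=O)cc(O)c1OCOCC[Si](C)(C)C | intermediate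
18 | 2-bromo-3-hydroxy-5-methoxy-4-{[2-(trimethylsilyl)ethoxy]methoxy}benzaldehyde | COc1cc(C=O)c(Br)c(O)c1OCOCC[Si](C)(C)C | intermediate
19 | 2-bromo-3-formyl-5-methoxy-6-{[2-(trimethylsilyl)ethoxy]methoxy}phenyl methanesulfonate | COc1cc(C=O)c(Br)c(OS(C)(=O)=O)c1OCOCC[Si](C)(C)C | intermediate
20 | 2-bromo-3-(formyloxy)-5-methoxy-6-{[2-(trimethylsilyl)ethoxy]methoxy}phenyl methanesulfonate | COc1cc(OC=O)c(Br)c(OS(C)(=O)=O)c1OCOCC[Si](C)(C)C | intermediate
21 | 2-bromo-3-hydroxy-5-methoxy-6-{[2-(trimethylsilyl)ethoxy]methoxy}phenyl methanesulfonate | COc1cc(O)c(Br)c(OS(C)(=O)=O)c1OCOCC[Si](C)(C)C | intermediate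
22 | 2-bromo-3-[2-(3,5-dimethoxyphenoxy)-3,5-dimethoxyphenoxy]-5-methoxy-6-{[2-(trimethylsilyl)ethoxy]methoxy}phenyl methanesulfonate | COc1cc(OC)cc(Oc2c(Oc3cc(OC)c(OCOCC[Si](C)(C)C)c(OS(C)(=O)=O)c3Br)cc(OC)cc2OC)c1 | intermediate
23 | 6-(3,5-dimethoxyphenoxy)-3,7,9-trimethoxy-2-{[2-(trimethylsilyl)ethoxy]methoxy}dibenzo[b,d]furan-1-yl methanesulfonate | COc1cc(OC)cc(Oc2c(OC)cc(OC)c3c2oc2cc(OC)c(OCOCC[Si](C)(C)C)c(OS(C)(=O)=O)c23)c1 | intermediate
24 | 6-(3,5-dimethoxyphenoxy)-3,7,9-trimethoxy-2-{[2-(trimethylsilyl)ethoxy]methoxy}dibenzo[b,d]furan-1-ol | COc1cc(OC)cc(Oc2c(OC)cc(OC)c3c2oc2cc(OC)c(OCOCC[Si](C)(C)C)c(O)c23)c1 | intermediate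
25 | 4-fluoro-3-methoxybenzaldehyde | COc1cc(C=O)ccc1F | starting material
26 | 2-bromo-4-fluoro-5-methoxybenzaldehyde | COc1cc(C=O)c(Br)cc1F | intermediate
27 | 2-bromo-4-(DBF-oxy)-5-methoxybenzaldehyde | COc1cc(OC)cc(Oc2c(OC)cc(OC)c3c2oc2cc(OC)c(OCOCC[Si](C)(C)C)c(Oc4cc(Br)c(C=O)cc4OC)c23)c1 | intermediate
28 | 2-(BIAR-oxy)-4-(DBF-oxy)-5-methoxybenzaldehyde | COc1cc(OC)cc(Oc2c(OC)cc(OC)c3c2oc2cc(OC)c(OCOCC[Si](C)(C)C)c(Oc4cc(Oc5cc(OC)cc(OC)c5-c5c(OC)cc(OC)cc5Oc5c(OC)cc(OC)cc5Oc5c(OC)cc(OC)cc5OC)c(C=O)cc4OC)c23)c1 | intermediate
29 | 2-(BIAR-oxy)-4-(DBF-oxy)-5-methoxyphenyl formate | COc1cc(OC)cc(Oc2c(OC)cc(OC)c3c2oc2cc(OC)c(OCOCC[Si](C)(C)C)c(Oc4cc(Oc5cc(OC)cc(OC)c5-c5c(OC)cc(OC)cc5Oc5c(OC)cc(OC)cc5Oc5c(OC)cc(OC)cc5OC)c(OC=O)cc4OC)c23)c1 | intermediate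
30 | 2-(BIAR-oxy)-4-(DBF-oxy)-5-methoxyphenol | COc1cc(OC)cc(Oc2c(OC)cc(OC)c3c2oc2cc(OC)c(OCOCC[Si](C)(C)C)c(Oc4cc(Oc5cc(OC)cc(OC)c5-c5c(OC)cc(OC)cc5Oc5c(OC)cc(OC)cc5Oc5c(OC)cc(OC)cc5OC)c(O)cc4OC)c23)c1 | intermediate
31 | 2-(BIAR-oxy)-4-(DBF-oxy)-4,5-dimethoxycyclohexa-2,5-dien-1-one (racemic at the ketal carbon) | COc1cc(OC)cc(Oc2c(OC)cc(OC)c3c2oc2cc(OC)c(OCOCC[Si](C)(C)C)c(OC4(OC)C=C(Oc5cc(OC)cc(OC)c5-c5c(OC)cc(OC)cc5Oc5c(OC)cc(OC)cc5Oc5c(OC)cc(OC)cc5OC)C(=O)C=C4OC)c23)c1 | intermediate
32 | dienone 31 without the SEM group (free 2-hydroxyl on the dibenzofuran, present as its tetrabutylammonium phenoxide) | COc1cc(OC)cc(Oc2c(OC)cc(OC)c3c2oc2cc(OC)c(O)c(OC4(OC)C=C(Oc5cc(OC)cc(OC)c5-c5c(OC)cc(OC)cc5Oc5c(OC)cc(OC)cc5Oc5c(OC)cc(OC)cc5OC)C(=O)C=C4OC)c23)c1 | intermediate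
33 | cyclised ketal: the c4 oxygen of 32 bonded to d6; ring D with d1 as ketal carbon (OMe), d2=d3 enol ether, d4 ketone, d5 and d6 sp3 (mixture of diastereomers) | COc1cc(OC)cc(Oc2c(OC)cc(OC)c3c2oc2cc(OC)c4c(c23)OC2(OC)C(OC)=CC(=O)C(Oc3cc(OC)cc(OC)c3-c3c(OC)cc(OC)cc3Oc3c(OC)cc(OC)cc3Oc3c(OC)cc(OC)cc3OC)C2O4)c1 | intermediate
34 | pentadeca-O-methyl ether of 35: all hydroxyls methylated except the ring-D hydroxyl on d4 | COc1cc(OC)cc(Oc2c(OC)cc(OC)c3c2oc2cc(OC)c4c(c23)Oc2c(OC)cc(O)c(Oc3cc(OC)cc(OC)c3-c3c(OC)cc(OC)cc3Oc3c(OC)cc(OC)cc3Oc3c(OC)cc(OC)cc3OC)c2O4)c1 | intermediate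
35 | CNP0192765.0 | Oc1cc(O)cc(Oc2c(O)cc(O)c3c2oc2cc(O)c4c(c23)Oc2c(O)cc(O)c(Oc3cc(O)cc(O)c3-c3c(O)cc(O)cc3Oc3c(O)cc(O)cc3Oc3c(O)cc(O)cc3O)c2O4)c1 | target

## Step count and least certain steps

Total: 24 steps. Longest linear sequence: 13 steps (16 to 35 through steps 11–17 and 19–24).

Step 23 (key step). The conjugate addition may lose out to three processes: slow cleavage of the aryl SEM ether by fluoride, collapse of the mixed aryl methyl ketal back to a quinone with expulsion of the left-half phenoxide, and addition of the phenoxide to the methoxy-bearing carbon d2, which gives a dienone that cannot aromatise. Fallback by known substitution and copper chemistry, setting out from 24 and 9: 24 would be coupled (Cs2CO3, DMSO) with 3-bromo-2,4-difluoro-5-methoxybenzaldehyde F1 (from 2-bromo-1,3-difluoro-4-methoxybenzene, LiN(iPr)2 at −78 °C, then DMF) at the fluorine para to the formyl group to give 3-bromo-4-(DBF-oxy)-2-fluoro-5-methoxybenzaldehyde F2. Phenol 9 would displace the ortho fluorine to give 2-(BIAR-oxy)-3-bromo-4-(DBF-oxy)-5-methoxybenzaldehyde F3, and Bu4NF would remove the SEM group to give the phenol F4. An intramolecular Ullmann etherification (CuI, N,N-dimethylglycine, Cs2CO3, 1,4-dioxane, 100 °C) at the bromide between the two aryloxy groups would close the dioxin to the dioxin aldehyde F5, and a Dakin oxidation through the formate F6 would come back to the route at 34.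

Step 7. Oxidative addition to the doubly ortho-substituted, electron-rich bromide 4 and C–O reductive elimination with the bulky phenoxide of 8 may be too slow, so that hydrodebromination of 4 or double arylation of 8 takes over. Fallback with the roles of the partners exchanged, setting out from 4 and 6: 4 would be converted (n-BuLi, B(OMe)3, then H2O2) into 2,4-dimethoxy-6-(2,4,6-trimethoxyphenoxy)phenol F7. F7 would be coupled under copper catalysis with an excess of dibromide 6 to give 2-bromo-2'-[2,4-dimethoxy-6-(2,4,6-trimethoxyphenoxy)phenoxy]-4,4',6,6'-tetramethoxy-1,1'-biphenyl F8. The remaining bromide, which no longer faces a free hydroxyl, would be exchanged for hydroxyl with KOH under palladium catalysis (Pd2(dba)3, tBuXPhos), which comes back to the route at 9.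

Step 12. Bromination may go partly to C6 (para to the free hydroxyl) or displace the formyl group, because both open positions are activated by one ortho and one para oxygen. Fallback that fixes the position through the starting material: commercial 2,3-dibromo-4-hydroxy-5-methoxybenzaldehyde would replace 16 and 17. Copper-mediated hydroxylation (NaOH, Cu powder, H2O) of the bromide ortho to the phenoxide would give 2-bromo-3,4-dihydroxy-5-methoxybenzaldehyde F9, and SEM protection of the hydroxyl para to the formyl group (as in step 11) comes back to the route at 18.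

Step 24. Cleavage of fifteen methyl ethers may stop short, the HBr formed may promote cyclodehydration of the E–F biphenol to a dibenzofuran, and the free polyphenol may oxidise during work-up. Fallback by nucleophilic instead of Lewis-acid dealkylation, from 34 directly to 35: sodium ethanethiolate (NaSEt) in DMF at 130 °C cleaves the methyl groups by SN2 attack under basic conditions, where acid-promoted dehydration cannot occur; it makes no new compound.

## Further compounds

F1 | step 23 | 3-bromo-2,4-difluoro-5-methoxybenzaldehyde | COc1cc(C=O)c(F)c(Br)c1F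
F2 | step 23 | 3-bromo-4-(DBF-oxy)-2-fluoro-5-methoxybenzaldehyde | COc1cc(OC)cc(Oc2c(OC)cc(OC)c3c2oc2cc(OC)c(OCOCC[Si](C)(C)C)c(Oc4c(Br)c(F)c(C=O)cc4OC)c23)c1
F3 | step 23 | 2-(BIAR-oxy)-3-bromo-4-(DBF-oxy)-5-methoxybenzaldehyde | COc1cc(OC)cc(Oc2c(OC)cc(OC)c3c2oc2cc(OC)c(OCOCC[Si](C)(C)C)c(Oc4c(Br)c(Oc5cc(OC)cc(OC)c5-c5c(OC)cc(OC)cc5Oc5c(OC)cc(OC)cc5Oc5c(OC)cc(OC)cc5OC)c(C=O)cc4OC)c23)c1
F4 | step 23 | phenol from F3 after loss of the SEM group (free 2-hydroxyl on the dibenzofuran) | COc1cc(OC)cc(Oc2c(OC)cc(OC)c3c2oc2cc(OC)c(O)c(Oc4c(Br)c(Oc5cc(OC)cc(OC)c5-c5c(OC)cc(OC)cc5Oc5c(OC)cc(OC)cc5Oc5c(OC)cc(OC)cc5OC)c(C=O)cc4OC)c23)c1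
F5 | step 23 | dioxin aldehyde: compound 34 with a formyl group in place of the d4 hydroxyl | COc1cc(OC)cc(Oc2c(OC)cc(OC)c3c2oc2cc(OC)c4c(c23)Oc2c(OC)cc(C=O)c(Oc3cc(OC)cc(OC)c3-c3c(OC)cc(OC)cc3Oc3c(OC)cc(OC)cc3Oc3c(OC)cc(OC)cc3OC)c2O4)c1
F6 | step 23 | formate ester of 34 (formyloxy on d4) | COc1cc(OC)cc(Oc2c(OC)cc(OC)c3c2oc2cc(OC)c4c(c23)Oc2c(OC)cc(OC=O)c(Oc3cc(OC)cc(OC)c3-c3c(OC)cc(OC)cc3Oc3c(OC)cc(OC)cc3Oc3c(OC)cc(OC)cc3OC)c2O4)c1
F7 | step 7 | 2,4-dimethoxy-6-(2,4,6-trimethoxyphenoxy)phenol | COc1cc(OC)c(O)c(Oc2c(OC)cc(OC)cc2OC)c1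
F8 | step 7 | 2-bromo-2'-[2,4-dimethoxy-6-(2,4,6-trimethoxyphenoxy)phenoxy]-4,4',6,6'-tetramethoxy-1,1'-biphenyl | COc1cc(Br)c(-c2c(OC)cc(OC)cc2Oc2c(OC)cc(OC)cc2Oc2c(OC)cc(OC)cc2OC)c(OC)c1
F9 | step 12 | 2-bromo-3,4-dihydroxy-5-methoxybenzaldehyde | COc1cc(C=O)c(Br)c(O)c1O
F0 | step 24 | none | none
A1 | alternative 1 | 2,3-dibromo-4-(3,5-dimethoxyphenoxy)-5-methoxybenzaldehyde | COc1cc(OC)cc(Oc2c(Br)c(Br)c(C=O)cc2OC)c1
A2 | alternative 1 | 6-(3,5-dimethoxyphenoxy)-3,7,9-trimethoxydibenzo[b,d]furan-1,2-diol | COc1cc(OC)cc(Oc2c(OC)cc(OC)c3c2oc2cc(OC)c(O)c(O)c23)c1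
A3 | alternative 2 | 2,3-dibromo-5-methoxy-1,4-benzoquinone | COC1=CC(=O)C(Br)=C(Br)C1=O
A4 | alternative 2 | 3-bromo-5-methoxy-2-(BIAR-oxy)-1,4-benzoquinone | COC1=CC(=O)C(Oc2cc(OC)cc(OC)c2-c2c(OC)cc(OC)cc2Oc2c(OC)cc(OC)cc2Oc2c(OC)cc(OC)cc2OC)=C(Br)C1=O
A5 | alternative 3 | 2-bromo-1-[2,4-dimethoxy-6-(2,4,6-trimethoxyphenoxy)phenoxy]-3,5-dimethoxybenzene | COc1cc(OC)c(Br)c(Oc2c(OC)cc(OC)cc2Oc2c(OC)cc(OC)cc2OC)c1
A6 | alternative 3 | ring-E pinacol boronate of the fully O-methylated pentacyclic core (boron on e6) | COc1cc(OC)cc(Oc2c(OC)cc(OC)c3c2oc2cc(OC)c4c(c23)Oc2c(OC)cc(OC)c(Oc3cc(OC)cc(OC)c3B3OC(C)(C)C(C)(C)O3)c2O4)c1
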